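I took each product to use one reagent and one substrate, and in both Thursday's run and the new flask the reagent charged equals the two substrates together. So one fraction f, what is left of the pair, is also the fraction of reagent left.

common to all: left-handed substrate 0.20 M; right-handed substrate 0.20 M; racemization catalyst 0.2 mol%
- Thursday's: reagent 2 equiv; free catalyst 2 mol%; run made earlier
- flask: reagent 2.00 equiv; free catalyst 1.3 mol%; time 15 min

Thursday's run (percent of the left-handed substrate and right-handed substrate together charged)

| time / min | left-handed product / % | right-handed product / % |
|---|---|---|
| 0.333 | 18.9 | 1.7 |
| 0.833 | 33.2 | 4.5 |
| 1.50 | 40.6 | 5.8 |
| 2.50 | 48.3 | 8.4 |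
| 3.00 | 51.1 | 8.3 |
| 5.00 | 54.7 | 12.5 |

(each reading ± 1 percentage point)

- free catalyst is single-handed; left-handed substrate and right-handed substrate are mirror images of each other, charged as a racemate, each of them at the stated concentration
- an excess is the difference of the two amounts in percent of their sum
- an excess is below zero if the other one leads
- no earlier run changes the charge of free catalyst; that part of a forecast is a guess

- left-handed product and right-handed product together, in percent of the left-handed substrate and right-handed substrate charged together, at 15 min
- excess of left-handed product over right-handed product in the product at 15 min
- whether the exchange between left-handed substrate and right-handed substrate keeps pace with the reaction: how far the product's excess at 15 min gets from its value without exchange to its value with instant exchange (above 80 % keeps pace, below 20 % hardly takes part, else lags behind)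

So the pair drains as a product of two falling amounts, and I didn't treat it as pseudo-first-order. If the rate follows reagent times substrate, it follows the square of f, and D, the inverse of f minus one, climbs in a straight line while the catalyst holds. On Thursday D went from 1.31 at 2.50 min to 2.05 at 5.00 min. That gives the slope g, the pair's clock rate, as a reading of 0.296 min⁻¹. But no run changes the free catalyst, so scaling g with loading is my guess: 0.192 min⁻¹ for the new flask, where 15 min count as 9.75 min of Thursday's time. Extending the line gives D = 3.45, so I reckoned y, the two products together, at 77.5 %.

The forecast gave a y of 82 %, higher than mine, an excess of 60 % and an exchange that lags behind, with the words “With 1.3 mol% I scale the resolving rates by about 0.65 (a guess)”.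

The new flask gave y = 73.5 %, an excess of 64.9 %, and exchange that lags behind at 53 % of the way.

    left-handed substrate + racemization catalyst ⇌ right-handed substrate + racemization catalyst, rate k1*[racemization catalyst]*[left-handed substrate] forward; the back reaction follows from the equilibrium constant (k = 25.0 M⁻¹ s⁻¹)
    2 racemization catalyst → spent catalyst (k = 36.0 M⁻¹ s⁻¹)
    reagent + free catalyst + left-handed substrate → free catalyst + left-handed product (k = 15.0 M⁻² s⁻¹)
    free catalyst ⇌ dormant form (K = 14.0, k = 0.00170 s⁻¹)
    reagent + free catalyst + right-handed substrate → free catalyst + right-handed product (k = 1.70 M⁻² s⁻¹)

So D there was 2.77, below my line. At 15.0 min the flask held free catalyst at 24.8 % of its charge and the dormant form at 75.2 %. Over the second half of the time its D climbed at 0.108 min⁻¹, less than the scaled g of 0.192 min⁻¹.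

The neighbour with 2.2 mol% of free catalyst also held 24.8 % of it at the end. So I scaled the flask's D by the ratio of the slopes, 0.325 min⁻¹ to 0.192 min⁻¹, which gives D = 4.69 and y = 82.4 %. The computed value is 80.5 %.

The numbers in the tables were generated by integration with constants of no real substance.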